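**Retrosynthetic overview**

- The C2 acetate comes from the C2 alcohol, which comes from 1,2-reduction of the enone carbonyl of a bicyclo[3.2.1]oct-3-ene-2,8-dione; the C3 enol methyl ether comes from O-methylation of the C3 enol.
- The bicycle comes from a stepwise [5+2] between the C6=C7 bond of (E)-isoelemicin and 5-allyl-2,3-dimethoxy-1,4-benzoquinone (bond C5–C6, then C1–C7) on a chiral Ti(IV) TADDOLate, which sets C5/C6; C7, C1 and later C2 are relayed from them.
- The quinone ring (C8, C1, C2, C3, C4, C5) comes from ring expansion of a squarate-derived 4-alkynyl-4-hydroxycyclobutenone, in the same flask as the cycloaddition.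
- Enabling feature: C8–C1–C2–C3 are four contiguous oxygen-bearing carbons (a squaric acid ring) closed by a C4(H)=C5(allyl) two-carbon unit (an alkyne), and the C8 carbonyl lies between C1 and C5, the termini of the five-carbon unit C1–C5, so the ring is a quinone that takes up an alkene across C1/C5.
- Ring order: four-membered ring (bought), six-membered ring (expansion), then five- and seven-membered rings (one cycloaddition).

Key step: step 3

Remark on numbering: C1–C8 are the atoms of the bicyclo[3.2.1]octane core of the target (C1 OMe bridgehead, C2 OAc, C3 OMe, C4 =CH, C5 allyl bridgehead, C6 Me, C7 aryl, C8 C=O) and are used for all precursors.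

The TADDOLate enantiomer meant is the one leaving open the face of C5 that leads to the (5S,6S) series; both antipodes of the ligand are equally available.

**Step 1**
Reactants: 1 elemicin (5-allyl-1,2,3-trimethoxybenzene)
Product: 2 (E)-isoelemicin (1,2,3-trimethoxy-5-[(1E)-prop-1-en-1-yl]benzene)
Conditions: RuHCl(CO)(PPh3)3 (1 mol %), PhMe, 80 °C
Reagents that add atoms: none
Why: Ru–H-catalysed alkene isomerization (hydrometalation/β-hydride elimination) moves the terminal double bond into conjugation with the arene, and the conjugated E isomer is the thermodynamic sink, which fixes the trans relation later transferred to C6/C7.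

**Step 2**
Reactants: 3 pent-1-en-4-yne; 4 dimethyl squarate (3,4-dimethoxycyclobut-3-ene-1,2-dione)
Product: 5 rac-4-hydroxy-2,3-dimethoxy-4-(pent-4-en-1-yn-1-yl)cyclobut-2-en-1-one
Conditions: 3, n-BuLi, THF, −78 °C; then 4, −78 °C; H2O
Reagents that add atoms: none
Why: 1,2-addition of the lithium acetylide to one of the two equivalent vinylogous-ester carbonyls of dimethyl squarate (standard squarate carbinol formation) should stop at the monoadduct at −78 °C because the alkoxide deactivates the remaining carbonyl; the carbinol centre is racemic and is erased in step 3.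

**Step 3**
Reactants: 5 rac-4-hydroxy-2,3-dimethoxy-4-(pent-4-en-1-yn-1-yl)cyclobut-2-en-1-one; 2 (E)-isoelemicin
Product: 7 (1R,5S,6S,7R)-5-allyl-3-hydroxy-1-methoxy-6-methyl-7-(3,4,5-trimethoxyphenyl)bicyclo[3.2.1]oct-3-ene-2,8-dione, via allyl(dimethoxy)benzoquinone 6 (not isolated)
Conditions: PhMe, 110 °C; then 2, TiCl2[TADDOLate] (3 equiv, the enantiomer that delivers the (5S,6S) product), CH2Cl2, −78 → −20 °C; H2O
Reagents that add atoms: none
Why: Heating opens the cyclobutenone by conrotatory 4π-electrocyclic ring opening (hydroxyl rotating outward) to a (2-alkynylethenyl)ketene, whose ketene carbon closes 6-endo on the distal alkyne carbon to a diradical that collapses by O-to-C hydrogen shift (Moore rearrangement of 4-alkynyl-4-hydroxycyclobutenones), so the four squarate carbons become C8, C1, C2, C3 and the alkyne carbons C4, C5 of the six-membered ring, an alkyl-substituted alkyne favouring this closure over the five-membered alkylidenecyclopentenedione mode. The chiral Ti(IV) then chelates the C3 carbonyl and the C2 methoxy oxygen, which makes C5 the electrophilic β-position; the CHMe carbon of 2 adds there and the benzylic cation is captured by the enol-ether carbon C1 (5-exo closure of the C1–C7–C6–C5–C8 ring, which at the same time completes the seven-membered ring), after which the C2 oxocarbenium loses its methyl as MeCl and the titanium enolate becomes the C3 enol. This is a stepwise perezone-type [5+2], whose closest known reaction type is the Ti(IV)-promoted reaction of 2-alkoxy-5-allyl-1,4-benzoquinones with (E)-propenylarenes together with the Ti–TADDOLate asymmetric variant of the quinone–styrene reaction. C5 and C6 are set in the first C–C bond, the face of C5 by the aryl groups of the TADDOLate and C6 by the compact approach with the trimethoxyphenyl ring stacked under the quinone; C7 follows because the cation closes anti to the C6 methyl (aryl endo, methyl exo, the trans relation of the E-alkene kept), and C1 is fixed by the bridge. The step needs attack at C5 and not at C4 (secured by chelation at the less hindered carbonyl, the one flanked by C4–H and not by the allyl-bearing carbon), C- and not O-closure (an O-closed oxocarbenium can reopen to the cation, whereas C-closure becomes irreversible through loss of the methyl group) and facial control (ligand).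

**Step 4**
Reactants: 7 (1R,5S,6S,7R)-5-allyl-3-hydroxy-1-methoxy-6-methyl-7-(3,4,5-trimethoxyphenyl)bicyclo[3.2.1]oct-3-ene-2,8-dione
Product: 8 (1R,5S,6S,7R)-5-allyl-1,3-dimethoxy-6-methyl-7-(3,4,5-trimethoxyphenyl)bicyclo[3.2.1]oct-3-ene-2,8-dione
Conditions: Me2SO4, K2CO3, acetone, rt
Reagents that add atoms: dimethyl sulfate COS(=O)(=O)OC
Why: O-alkylation of the acidic C3 enol (a diosphenol, enolisable only toward C4 because C1 is quaternary) with a hard methylating agent and a weak non-nucleophilic base should give the 3-methoxy enone without cleaving the non-enolisable β-dicarbonyl unit at C1.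

**Step 5**
Reactants: 8 (1R,5S,6S,7R)-5-allyl-1,3-dimethoxy-6-methyl-7-(3,4,5-trimethoxyphenyl)bicyclo[3.2.1]oct-3-ene-2,8-dione
Product: 9 (1S,2R,5S,6S,7R)-5-allyl-2-hydroxy-1,3-dimethoxy-6-methyl-7-(3,4,5-trimethoxyphenyl)bicyclo[3.2.1]oct-3-en-8-one
Conditions: NaBH4, CeCl3·7H2O, MeOH, −78 °C
Reagents that add atoms: none
Why: Luche reduction is 1,2-selective and favours the conjugated C2 carbonyl over the C8 ketone held between two quaternary bridgeheads, and hydride should reach C2 from the face opposite the endo aryl group, which sets the (2R) carbinol with its oxygen on the aryl-bearing side.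

**Step 6**
Reactants: 9 (1S,2R,5S,6S,7R)-5-allyl-2-hydroxy-1,3-dimethoxy-6-methyl-7-(3,4,5-trimethoxyphenyl)bicyclo[3.2.1]oct-3-en-8-one
Product: 10 (1S,2R,5S,6S,7R)-5-allyl-1,3-dimethoxy-6-methyl-8-oxo-7-(3,4,5-trimethoxyphenyl)bicyclo[3.2.1]oct-3-en-2-yl acetate
Conditions: Ac2O, pyridine, DMAP (cat.), CH2Cl2, rt
Reagents that add atoms: acetic anhydride CC(=O)OC(C)=O
Why: DMAP-catalysed acylation of the secondary allylic alcohol touches no stereocentre and leaves the enol ether, the ketone and the allyl group unchanged.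

**Compound list**

1 | elemicin (5-allyl-1,2,3-trimethoxybenzene) | C=CCc1cc(OC)c(OC)c(OC)c1 | starting material
2 | (E)-isoelemicin | C/C=C/c1cc(OC)c(OC)c(OC)c1 | intermediate
3 | pent-1-en-4-yne | C#CCC=C | starting material
4 | dimethyl squarate | COC1=C(OC)C(=O)C1=O | starting material
5 | rac-4-hydroxy-2,3-dimethoxy-4-(pent-4-en-1-yn-1-yl)cyclobut-2-en-1-one | COC1=C(OC)C(O)(C#CCC=C)C1=O | intermediate
6 | 5-allyl-2,3-dimethoxy-1,4-benzoquinone | C=CCC1=CC(=O)C(OC)=C(OC)C1=O | intermediate (not isolated)
7 | (1R,5S,6S,7R)-5-allyl-3-hydroxy-1-methoxy-6-methyl-7-(3,4,5-trimethoxyphenyl)bicyclo[3.2.1]oct-3-ene-2,8-dione (6-exo-methyl, 7-endo-aryl) | C=CC[C@]12C=C(O)C(=O)[C@](OC)(C1=O)[C@@H](c1cc(OC)c(OC)c(OC)c1)[C@@H]2C | intermediate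
8 | (1R,5S,6S,7R)-5-allyl-1,3-dimethoxy-6-methyl-7-(3,4,5-trimethoxyphenyl)bicyclo[3.2.1]oct-3-ene-2,8-dione | C=CC[C@]12C=C(OC)C(=O)[C@](OC)(C1=O)[C@@H](c1cc(OC)c(OC)c(OC)c1)[C@@H]2C | intermediate
9 | (1S,2R,5S,6S,7R)-5-allyl-2-hydroxy-1,3-dimethoxy-6-methyl-7-(3,4,5-trimethoxyphenyl)bicyclo[3.2.1]oct-3-en-8-one | C=CC[C@]12C=C(OC)[C@@H](O)[C@](OC)(C1=O)[C@@H](c1cc(OC)c(OC)c(OC)c1)[C@@H]2C | intermediate
10 | (1S,2R,5S,6S,7R)-5-allyl-1,3-dimethoxy-6-methyl-8-oxo-7-(3,4,5-trimethoxyphenyl)bicyclo[3.2.1]oct-3-en-2-yl acetate | C=CC[C@]12C=C(OC)[C@@H](OC(C)=O)[C@](OC)(C1=O)[C@@H](c1cc(OC)c(OC)c(OC)c1)[C@@H]2C | target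

Total step count: 6. Longest linear sequence: 5 steps (steps 2–6 from 3 and 4, or steps 1 and 3–6 from 1).

**Steps most likely to fail**

1. Step 3. The titanium may bind the other carbonyl, so that the alkene bonds at the unsubstituted C4 instead of C5; the benzylic cation may be captured by oxygen; or facial discrimination at the quaternary centre may be weak. The fallback sets out from 3 and 4 and comes back to the route at 8. Hydrozirconation of 3 with Cp2Zr(H)Cl and iodinolysis should give (E)-1-iodopenta-1,4-diene F1. Iodine–lithium exchange (t-BuLi, Et2O, −78 °C), addition to 4 and trapping of the alkoxide with MeOTf should give 2,3,4-trimethoxy-4-[(1E)-penta-1,4-dien-1-yl]cyclobut-2-en-1-one F2. Heating in toluene should ring-expand it by 4π-opening, 6π-closure and tautomerisation to 6-allyl-2,3,4-trimethoxyphenol F3, and PhI(OAc)2 in MeOH should convert this p-methoxyphenol into 2-allyl-4,4,5,6-tetramethoxycyclohexa-2,5-dien-1-one F4. Ionisation of the ketal (TMSOTf, CH2Cl2, −78 °C) in the presence of 2 is the cationic perezone-type [5+2] of quinone monoketals with (E)-propenylarenes; only C1 and C5 can be its termini and the C3 methoxy group is already in place, so it should give racemic 8 F5. Preparative chromatography on a chiral stationary phase then separates 8 from its enantiomer ent-8 F6.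

2. Step 5. Hydride may be delivered to the strained C8 ketone as well (possibly helped by chelation to the C1 methoxy group), so that the two carbonyls are not told apart. The fallback sets out from 8 and comes back at 10. Reduction of both carbonyls (NaBH4, MeOH, 0 °C) should give (1R,2R,5S,6S,7R,8S)-5-allyl-1,3-dimethoxy-6-methyl-7-(3,4,5-trimethoxyphenyl)bicyclo[3.2.1]oct-3-ene-2,8-diol F7. Acetylation of only the less hindered allylic C2 hydroxyl (Ac2O, pyridine, 0 °C, no DMAP; the C8 hydroxyl lies between two quaternary carbons) should give the 2-monoacetate of this diol F8. Oxidation of the C8 carbinol with Dess–Martin periodinane then gives 10.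

3. Step 2. The base may also metalate the doubly activated CH2 of 3 (propargyl–allenyl isomerisation, dianion formation), and a second addition to the squarate may occur. The fallback sets out from 4 and comes back at 5. Lithium (trimethylsilyl)acetylide adds to 4 to give 4-hydroxy-2,3-dimethoxy-4-[(trimethylsilyl)ethynyl]cyclobut-2-en-1-one F9. Buffered desilylation (TBAF, AcOH, THF, 0 °C) gives 4-ethynyl-4-hydroxy-2,3-dimethoxycyclobut-2-en-1-one F10. Copper-catalysed coupling of the terminal alkyne with allyl bromide (CuI cat., K2CO3, Bu4NI, DMF, rt) then installs the skipped enyne of 5 without any free acetylide of 3.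

**Further compounds**

F1 | step 3 | (E)-1-iodopenta-1,4-diene | I/C=C/CC=C
F2 | step 3 | rac-2,3,4-trimethoxy-4-[(1E)-penta-1,4-dien-1-yl]cyclobut-2-en-1-one | COC1=C(OC)C(OC)(/C=C/CC=C)C1=O
F3 | step 3 | 6-allyl-2,3,4-trimethoxyphenol | C=CCc1cc(OC)c(OC)c(OC)c1O
F4 | step 3 | 2-allyl-4,4,5,6-tetramethoxycyclohexa-2,5-dien-1-one | C=CCC1=CC(OC)(OC)C(OC)=C(OC)C1=O
F5 | step 3 | racemic 8 (both enantiomers, 1:1) | C=CC[C@]12C=C(OC)C(=O)[C@](OC)(C1=O)[C@@H](c1cc(OC)c(OC)c(OC)c1)[C@@H]2C.C=CC[C@@]12C=C(OC)C(=O)[C@@](OC)(C1=O)[C@H](c1cc(OC)c(OC)c(OC)c1)[C@H]2C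
F6 | step 3 | ent-8, (1S,5R,6R,7S)-5-allyl-1,3-dimethoxy-6-methyl-7-(3,4,5-trimethoxyphenyl)bicyclo[3.2.1]oct-3-ene-2,8-dione | C=CC[C@@]12C=C(OC)C(=O)[C@@](OC)(C1=O)[C@H](c1cc(OC)c(OC)c(OC)c1)[C@H]2C
F7 | step 5 | (1R,2R,5S,6S,7R,8S)-5-allyl-1,3-dimethoxy-6-methyl-7-(3,4,5-trimethoxyphenyl)bicyclo[3.2.1]oct-3-ene-2,8-diol (8-OH on the side of the C6–C7 bridge) | C=CC[C@]12C=C(OC)[C@@H](O)[C@](OC)([C@H]1O)[C@@H](c1cc(OC)c(OC)c(OC)c1)[C@@H]2C
F8 | step 5 | (1R,2R,5S,6S,7R,8S)-5-allyl-8-hydroxy-1,3-dimethoxy-6-methyl-7-(3,4,5-trimethoxyphenyl)bicyclo[3.2.1]oct-3-en-2-yl acetate | C=CC[C@]12C=C(OC)[C@@H](OC(C)=O)[C@](OC)([C@H]1O)[C@@H](c1cc(OC)c(OC)c(OC)c1)[C@@H]2C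
F9 | step 2 | rac-4-hydroxy-2,3-dimethoxy-4-[(trimethylsilyl)ethynyl]cyclobut-2-en-1-one | COC1=C(OC)C(O)(C#C[Si](C)(C)C)C1=O
F10 | step 2 | rac-4-ethynyl-4-hydroxy-2,3-dimethoxycyclobut-2-en-1-one | COC1=C(OC)C(O)(C#C)C1=O
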